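**Retrosynthetic overview**
- Ring B is cut last at C3=C4: intramolecular aldol condensation of the C10 aldehyde (α-carbon C3) onto an aryl aldehyde that is C4; the C7 phenol is then freed from an isopropyl ether.
- The route rests on ring A being a benzene with four neighbouring substituents (C4 on C4a, C1 on C8a, OMe on C8, OH on C7) in which C8a is wedged between C1 and the C8 oxygen. Ring A is therefore built around the finished C1–C8a bond: 3-isopropoxyfuran adds across the alkyne of a 4-aryl-but-2-ynal (bonds C8–C8a and C4a–C5) and the oxygen bridge opens to the C8 phenol.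
- The ynal comes from a terminal alkyne by formylation; C1 and C2 are set together by a copper/amine propargylic alkylation of 4,4-dimethoxybutanal with the propargylic acetate of veratraldehyde.
- Ring order: ring C is bought (veratraldehyde), ring A is formed in step 8, ring B in step 11.

Key step: step 8

Assumption: in step 4 each catalyst is taken to control one centre; the amine antipode follows the usual shielding model of diarylprolinol silyl ethers, and the pybox antipode written is the one assumed to give the (R)-benzylic centre, its mirror image being used if the sense proves opposite.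

Step 1
Reactants: 1 veratraldehyde
Product: 2 rac-1-(3,4-dimethoxyphenyl)prop-2-yn-1-ol
Conditions: HC≡CMgBr (1.3 equiv, 0.5 M in THF), THF, 0 °C → rt; aq. NH4Cl
Reagents that add atoms: ethynylmagnesium bromide, C#C[Mg]Br
Why: Grignard addition of the acetylide to a non-enolizable aldehyde should be clean, and the carbinol centre may stay racemic because it is erased in the copper allenylidene of step 4.

Step 2
Reactants: 2 rac-1-(3,4-dimethoxyphenyl)prop-2-yn-1-ol
Product: 3 rac-1-(3,4-dimethoxyphenyl)prop-2-yn-1-yl acetate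
Conditions: Ac2O, Et3N, DMAP (5 mol%), CH2Cl2, 0 °C → rt
Reagents that add atoms: acetic anhydride, CC(=O)OC(C)=O
Why: DMAP-catalysed O-acylation of the secondary propargylic alcohol installs the acetate leaving group needed for the propargylic substitution.

Step 3
Reactants: 4 methyl 4,4-dimethoxybutanoate
Product: 5 4,4-dimethoxybutanal
Conditions: i-Bu2AlH (1.05 equiv), CH2Cl2, −78 °C; aq. potassium sodium tartrate
Reagents that add atoms: none
Why: Partial ester reduction with i-Bu2AlH at −78 °C should stop at the aldehyde because the tetrahedral aluminium alkoxide survives until work-up, the dimethyl acetal being inert to hydride.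

Step 4
Reactants: 3 rac-1-(3,4-dimethoxyphenyl)prop-2-yn-1-yl acetate; 5 4,4-dimethoxybutanal
Product: 7 (2S,3R)-2-(2,2-dimethoxyethyl)-3-(3,4-dimethoxyphenyl)pent-4-yn-1-ol, via pentynal 6 (not isolated)
Conditions: CuOTf·0.5C6H6 (5 mol%), (S,S)-Ph-pybox (6 mol%), (R)-diphenylprolinol trimethylsilyl ether (20 mol%), i-Pr2NEt (1.2 equiv), 5 (2.5 equiv), THF, −10 °C; then NaBH4, MeOH, −10 → 0 °C
Reagents that add atoms: none
Why: Cooperative copper/enamine propargylic alkylation (Nishibayashi type) in which the copper acetylide of 3 loses acetate to a copper allenylidene whose γ-carbon is attacked by the enamine of 5; the pybox ligand differentiates the faces of the allenylidene and sets the benzylic centre (R in 7, future C1), the prolinol silyl ether shields one enamine face and sets the α-centre (S, future C2), both enantiomers of 3 converge through the allenylidene, and NaBH4 in the same flask removes the epimerizable aldehyde.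

Step 5
Reactants: 7 (2S,3R)-2-(2,2-dimethoxyethyl)-3-(3,4-dimethoxyphenyl)pent-4-yn-1-ol
Product: 8 tert-butyl{[(2S,3R)-2-(2,2-dimethoxyethyl)-3-(3,4-dimethoxyphenyl)pent-4-yn-1-yl]oxy}dimethylsilane
Conditions: TBSCl, imidazole, DMF, rt
Reagents that add atoms: tert-butyldimethylsilyl chloride, CC(C)(C)[Si](C)(C)Cl
Why: Imidazole-promoted silylation of a primary alcohol gives a C9 protecting group that should survive butyllithium and the cycloaddition and fall together with the acetal in step 10.

Step 6
Reactants: 8 tert-butyl{[(2S,3R)-2-(2,2-dimethoxyethyl)-3-(3,4-dimethoxyphenyl)pent-4-yn-1-yl]oxy}dimethylsilane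
Product: 10 (4S,5S)-5-{[tert-butyl(dimethyl)silyl]oxymethyl}-4-(3,4-dimethoxyphenyl)-7,7-dimethoxyhept-2-ynal, via lithium acetylide 9 (not isolated)
Conditions: n-BuLi (1.05 equiv), THF, −78 °C; DMF (2 equiv), −78 → −20 °C; inverse quench into cold aq. KH2PO4/MTBE
Reagents that add atoms: N,N-dimethylformamide, CN(C)C=O
Why: The sp C–H is far more acidic than the benzylic propargylic C–H, so n-BuLi should metalate only the alkyne, and formylation of the acetylide with DMF followed by inverse quench into phosphate buffer releases the ynal without exposing it to free amine or base, which protects C1 from propargyl–allenyl isomerization.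

Step 7
Reactants: 11 3-bromofuran
Product: 12 3-isopropoxyfuran
Conditions: i-PrOH (solvent), CuI (10 mol%), 3,4,7,8-tetramethyl-1,10-phenanthroline (20 mol%), Cs2CO3 (1.5 equiv), sealed tube, 110 °C; distillation
Reagents that add atoms: propan-2-ol, CC(C)O
Why: Ligand-accelerated Ullmann-type C–O coupling of a heteroaryl bromide with a secondary alcohol under CuI/phenanthroline catalysis should give the volatile enol-ether furan, which is distilled and stored cold over K2CO3.

Step 8
Reactants: 10 (4S,5S)-5-{[tert-butyl(dimethyl)silyl]oxymethyl}-4-(3,4-dimethoxyphenyl)-7,7-dimethoxyhept-2-ynal; 12 3-isopropoxyfuran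
Product: 14 2-[(1S,2S)-2-{[tert-butyl(dimethyl)silyl]oxymethyl}-1-(3,4-dimethoxyphenyl)-4,4-dimethoxybutyl]-3-hydroxy-4-(propan-2-yloxy)benzaldehyde, via oxanorbornadiene 13 (not isolated)
Conditions: 12 (3 equiv), PhMe (1 M), 23 → 50 °C, Ar, dark; then SiO2, CH2Cl2, rt
Reagents that add atoms: none
Why: Normal-demand Diels–Alder reaction between the electron-rich furan and the formyl-activated alkyne, in which furan C2 (the enol-ether β-carbon, largest HOMO coefficient) bonds to the ynal β-carbon (future C8a) and furan C5 to the formyl-bearing carbon (future C4a), giving 7-oxanorbornadiene 13 in a concerted, asynchronous [4+2]; the closest known reaction type is the cycloaddition of 3-alkoxyfurans and other furans with acetylenic aldehydes and esters followed by phenol formation. The bridge then opens by heterolysis of the C5–O bond, the only one whose cation is a vinylogous oxocarbenium ion through the isopropoxy group on C7, and loss of the C8 proton aromatizes, so the furan oxygen ends as the C8 hydroxyl. Ring A is thus closed by an intermolecular [4+2] cycloaddition (two new sigma bonds, six-membered carbocycle), not by cyclization of a chain. No stereocentre is formed in the product, since both bridgehead centres of 13 vanish on aromatization and C1 and C2 are spectators. The selectivity needed is regiochemical, head-to-tail orientation in the cycloaddition and C5–O over C8–O cleavage, and both are secured by the push of the 3-alkoxy group and the pull of the formyl group. The neutral, amine-free medium keeps the acidic C1–H from propargyl–allenyl isomerization, and the excess of furan offsets the hindrance at the branched alkyne terminus.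

Step 9
Reactants: 14 2-[(1S,2S)-2-{[tert-butyl(dimethyl)silyl]oxymethyl}-1-(3,4-dimethoxyphenyl)-4,4-dimethoxybutyl]-3-hydroxy-4-(propan-2-yloxy)benzaldehyde
Product: 15 2-[(1S,2S)-2-{[tert-butyl(dimethyl)silyl]oxymethyl}-1-(3,4-dimethoxyphenyl)-4,4-dimethoxybutyl]-3-methoxy-4-(propan-2-yloxy)benzaldehyde
Conditions: MeI (3 equiv), K2CO3 (2 equiv), DMF, rt → 40 °C
Reagents that add atoms: iodomethane, CI
Why: Williamson etherification of the phenoxide, the only acidic site, fixes the C8 methoxy group, the aryl aldehyde being non-enolizable and the acetal and silyl ether stable to carbonate.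

Step 10
Reactants: 15 2-[(1S,2S)-2-{[tert-butyl(dimethyl)silyl]oxymethyl}-1-(3,4-dimethoxyphenyl)-4,4-dimethoxybutyl]-3-methoxy-4-(propan-2-yloxy)benzaldehyde
Product: 16 2-[(1S,2S)-1-(3,4-dimethoxyphenyl)-2-(hydroxymethyl)-4-oxobutyl]-3-methoxy-4-(propan-2-yloxy)benzaldehyde
Conditions: 1 M aq. HCl/THF (1:3), rt
Reagents that add atoms: water, O
Why: Aqueous acid hydrolyses the dimethyl acetal to the C10 aldehyde and cleaves the primary silyl ether while aryl ethers and the aryl aldehyde are untouched, and the product is expected as a ring–chain mixture with its five-membered lactol, which does not matter for step 11.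

Step 11
Reactants: 16 2-[(1S,2S)-1-(3,4-dimethoxyphenyl)-2-(hydroxymethyl)-4-oxobutyl]-3-methoxy-4-(propan-2-yloxy)benzaldehyde
Product: 18 (1S,2R)-1-(3,4-dimethoxyphenyl)-2-(hydroxymethyl)-8-methoxy-7-(propan-2-yloxy)-1,2-dihydronaphthalene-3-carbaldehyde, via aldol adduct 17 (not isolated)
Conditions: Bn2NH·CF3CO2H (0.5 equiv), PhMe (0.02 M), 50 °C
Reagents that add atoms: none
Why: Amine-salt-mediated intramolecular aldol condensation in which the enamine of the only enolizable aldehyde (C10, nucleophilic at C3) adds to the aryl aldehyde C4 in a 6-(enolexo)-exo-trig closure of ring B and E1cB loss of water is driven by conjugation with ring A; C2 is β to the enolizing carbonyl and C1 is a diarylmethine, so neither centre should epimerize.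

Step 12
Reactants: 18 (1S,2R)-1-(3,4-dimethoxyphenyl)-2-(hydroxymethyl)-8-methoxy-7-(propan-2-yloxy)-1,2-dihydronaphthalene-3-carbaldehyde
Product: 19 vitekwangin B, (1S,2R)-1-(3,4-dimethoxyphenyl)-7-hydroxy-2-(hydroxymethyl)-8-methoxy-1,2-dihydronaphthalene-3-carbaldehyde
Conditions: BCl3 (1 M in CH2Cl2, 3 equiv), CH2Cl2, −78 → −20 °C; then MeOH, aq. NaHCO3
Reagents that add atoms: none
Why: BCl3 dealkylation of an aryl isopropyl ether proceeds by O-coordination and loss of the secondary alkyl group as 2-chloropropane at temperatures where aryl methyl ethers should survive, and the borate esters of the phenol and the primary alcohol are hydrolysed on work-up.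

**Compound list**
1 | veratraldehyde (3,4-dimethoxybenzaldehyde) | COc1ccc(C=O)cc1OC | starting material
2 | rac-1-(3,4-dimethoxyphenyl)prop-2-yn-1-ol | COc1ccc(C(O)C#C)cc1OC | intermediate
3 | rac-1-(3,4-dimethoxyphenyl)prop-2-yn-1-yl acetate | COc1ccc(C(OC(C)=O)C#C)cc1OC | intermediate
4 | methyl 4,4-dimethoxybutanoate | COC(=O)CCC(OC)OC | starting material
5 | 4,4-dimethoxybutanal | O=CCCC(OC)OC | intermediate
6 | (2S,3R)-2-(2,2-dimethoxyethyl)-3-(3,4-dimethoxyphenyl)pent-4-ynal | COc1ccc([C@H]([C@@H](C=O)CC(OC)OC)C#C)cc1OC | intermediate (not isolated)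
7 | (2S,3R)-2-(2,2-dimethoxyethyl)-3-(3,4-dimethoxyphenyl)pent-4-yn-1-ol | COc1ccc([C@H]([C@@H](CO)CC(OC)OC)C#C)cc1OC | intermediate
8 | tert-butyl{[(2S,3R)-2-(2,2-dimethoxyethyl)-3-(3,4-dimethoxyphenyl)pent-4-yn-1-yl]oxy}dimethylsilane | COc1ccc([C@H]([C@@H](CO[Si](C)(C)C(C)(C)C)CC(OC)OC)C#C)cc1OC | intermediate
9 | lithium acetylide of 8 | COc1ccc([C@H]([C@@H](CO[Si](C)(C)C(C)(C)C)CC(OC)OC)C#C[Li])cc1OC | intermediate (not isolated)
10 | (4S,5S)-5-{[tert-butyl(dimethyl)silyl]oxymethyl}-4-(3,4-dimethoxyphenyl)-7,7-dimethoxyhept-2-ynal | COc1ccc([C@H]([C@@H](CO[Si](C)(C)C(C)(C)C)CC(OC)OC)C#CC=O)cc1OC | intermediate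
11 | 3-bromofuran | Brc1ccoc1 | starting material
12 | 3-isopropoxyfuran | CC(C)Oc1ccoc1 | intermediate
13 | 3-[(1S,2S)-2-{[tert-butyl(dimethyl)silyl]oxymethyl}-1-(3,4-dimethoxyphenyl)-4,4-dimethoxybutyl]-5-(propan-2-yloxy)-7-oxabicyclo[2.2.1]hepta-2,5-diene-2-carbaldehyde, both bridgehead diastereomers | COc1ccc([C@H]([C@@H](CO[Si](C)(C)C(C)(C)C)CC(OC)OC)C2=C(C=O)C3OC2C(OC(C)C)=C3)cc1OC | intermediate (not isolated)
14 | 2-[(1S,2S)-2-{[tert-butyl(dimethyl)silyl]oxymethyl}-1-(3,4-dimethoxyphenyl)-4,4-dimethoxybutyl]-3-hydroxy-4-(propan-2-yloxy)benzaldehyde | COc1ccc([C@H]([C@@H](CO[Si](C)(C)C(C)(C)C)CC(OC)OC)c2c(C=O)ccc(OC(C)C)c2O)cc1OC | intermediate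
15 | 2-[(1S,2S)-2-{[tert-butyl(dimethyl)silyl]oxymethyl}-1-(3,4-dimethoxyphenyl)-4,4-dimethoxybutyl]-3-methoxy-4-(propan-2-yloxy)benzaldehyde | COc1ccc([C@H]([C@@H](CO[Si](C)(C)C(C)(C)C)CC(OC)OC)c2c(C=O)ccc(OC(C)C)c2OC)cc1OC | intermediate
16 | 2-[(1S,2S)-1-(3,4-dimethoxyphenyl)-2-(hydroxymethyl)-4-oxobutyl]-3-methoxy-4-(propan-2-yloxy)benzaldehyde (open form, in equilibrium with its five-membered lactol) | COc1ccc([C@H]([C@@H](CO)CC=O)c2c(C=O)ccc(OC(C)C)c2OC)cc1OC | intermediate
17 | (1S,2R)-1-(3,4-dimethoxyphenyl)-4-hydroxy-2-(hydroxymethyl)-8-methoxy-7-(propan-2-yloxy)-1,2,3,4-tetrahydronaphthalene-3-carbaldehyde, mixture at C3 and C4 | COc1ccc([C@H]2c3c(ccc(OC(C)C)c3OC)C(O)C(C=O)[C@@H]2CO)cc1OC | intermediate (not isolated)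
18 | (1S,2R)-1-(3,4-dimethoxyphenyl)-2-(hydroxymethyl)-8-methoxy-7-(propan-2-yloxy)-1,2-dihydronaphthalene-3-carbaldehyde (trans) | COc1ccc([C@H]2c3c(ccc(OC(C)C)c3OC)C=C(C=O)[C@@H]2CO)cc1OC | intermediate
19 | vitekwangin B, (1S,2R)-1-(3,4-dimethoxyphenyl)-7-hydroxy-2-(hydroxymethyl)-8-methoxy-1,2-dihydronaphthalene-3-carbaldehyde (trans) | COc1ccc([C@H]2c3c(ccc(O)c3OC)C=C(C=O)[C@@H]2CO)cc1OC | target

Total step count: 12. Longest linear sequence: 10 steps (1, 2, 4, 5, 6, 8, 9, 10, 11, 12 from veratraldehyde).

**Steps most likely to fail**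

Step 8. The cycloaddition may be slow at the branched alkyne terminus, so that the ynal isomerizes to the allenal or oligomerizes first, or the furan may add in conjugate fashion without closing the second bond. The fallback replaces the formyl activating group by an ester that tolerates prolonged heating; it sets out from 8 and returns at 15. Metalation of 8 (n-BuLi, THF, −78 °C) and acylation with methyl chloroformate should give the methyl ynoate F1. Heating F1 with 12 (toluene, 100–110 °C, sealed) should bring about the same cycloaddition and ring opening, as is known for acetylenic esters and furans, and give the hydroxybenzoate F2. MeI/K2CO3 should give the methoxybenzoate F3, i-Bu2AlH (CH2Cl2, −78 → 0 °C) the benzylic alcohol F4, and MnO2 (CH2Cl2, rt) the aldehyde 15.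

Step 4. Diastereocontrol may be insufficient if the two catalysts are mismatched, C2 may erode by enamine-mediated epimerization before reduction, and the electron-rich acetate may ionize without copper and give a racemic background reaction. The fallback uses stereodivergent iridium/amine allylation, in which each catalyst fixes one centre independently, and then converts the vinyl group into the ynal; it sets out from 1 (with 5) and returns at 10. Vinylmagnesium bromide and 1 should give the racemic allylic alcohol F5. F5 and 5 with [Ir(cod)Cl]2, a chiral phosphoramidite–olefin ligand, diphenylprolinol trimethylsilyl ether and dimethyl hydrogen phosphate (1,2-dichloroethane, rt) should give the pentenal F6, the antipodes of ligand and amine being chosen for the (2S,3S) isomer. NaBH4 should give the pentenol F7 and TBSCl/imidazole the silyl ether F8. OsO4 (cat.)/NaIO4 with 2,6-lutidine in dioxane–water should cleave the vinyl group to the α-aryl aldehyde F9, and CBr4/PPh3 (CH2Cl2, 0 °C) should give the dibromoalkene F10. n-BuLi (2.1 equiv, THF, −78 °C), then DMF and the phosphate quench of step 6, should give 10 directly.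

Step 12. The Lewis acid may also remove the flanking C8 methyl ether or degrade the electron-rich enal and its primary alcohol. The fallback carries the C7 oxygen as an acid-labile 4-methoxybenzyl ether so that no Lewis-acid dealkylation is needed; it sets out from 11 and 10 and returns at 19. Coupling of 11 with 4-methoxybenzyl alcohol (CuI, 3,4,7,8-tetramethyl-1,10-phenanthroline, Cs2CO3, toluene, 110 °C) should give the benzyloxyfuran F11. F11 and 10 under the conditions of step 8 should give the phenol F12, and MeI/K2CO3 the methyl ether F13. CF3CO2H/CH2Cl2/H2O with anisole (0 °C → rt) should remove the 4-methoxybenzyl ether, the acetal and the silyl ether in one operation and give the phenolic hydroxy dialdehyde F14. Bn2NH·CF3CO2H as in step 11 should then close ring B and give 19.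

**Further compounds**
F1 | step 8 | methyl (4S,5S)-5-{[tert-butyl(dimethyl)silyl]oxymethyl}-4-(3,4-dimethoxyphenyl)-7,7-dimethoxyhept-2-ynoate | COc1ccc([C@H]([C@@H](CO[Si](C)(C)C(C)(C)C)CC(OC)OC)C#CC(=O)OC)cc1OC
F2 | step 8 | methyl 2-[(1S,2S)-2-{[tert-butyl(dimethyl)silyl]oxymethyl}-1-(3,4-dimethoxyphenyl)-4,4-dimethoxybutyl]-3-hydroxy-4-(propan-2-yloxy)benzoate | COc1ccc([C@H]([C@@H](CO[Si](C)(C)C(C)(C)C)CC(OC)OC)c2c(C(=O)OC)ccc(OC(C)C)c2O)cc1OC
F3 | step 8 | methyl 2-[(1S,2S)-2-{[tert-butyl(dimethyl)silyl]oxymethyl}-1-(3,4-dimethoxyphenyl)-4,4-dimethoxybutyl]-3-methoxy-4-(propan-2-yloxy)benzoate | COc1ccc([C@H]([C@@H](CO[Si](C)(C)C(C)(C)C)CC(OC)OC)c2c(C(=O)OC)ccc(OC(C)C)c2OC)cc1OC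
F4 | step 8 | {2-[(1S,2S)-2-{[tert-butyl(dimethyl)silyl]oxymethyl}-1-(3,4-dimethoxyphenyl)-4,4-dimethoxybutyl]-3-methoxy-4-(propan-2-yloxy)phenyl}methanol | COc1ccc([C@H]([C@@H](CO[Si](C)(C)C(C)(C)C)CC(OC)OC)c2c(CO)ccc(OC(C)C)c2OC)cc1OC
F5 | step 4 | rac-1-(3,4-dimethoxyphenyl)prop-2-en-1-ol | COc1ccc(C(O)C=C)cc1OC
F6 | step 4 | (2S,3S)-2-(2,2-dimethoxyethyl)-3-(3,4-dimethoxyphenyl)pent-4-enal | COc1ccc([C@H]([C@@H](C=O)CC(OC)OC)C=C)cc1OC
F7 | step 4 | (2S,3S)-2-(2,2-dimethoxyethyl)-3-(3,4-dimethoxyphenyl)pent-4-en-1-ol | COc1ccc([C@H]([C@@H](CO)CC(OC)OC)C=C)cc1OC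
F8 | step 4 | tert-butyl{[(2S,3S)-2-(2,2-dimethoxyethyl)-3-(3,4-dimethoxyphenyl)pent-4-en-1-yl]oxy}dimethylsilane | COc1ccc([C@H]([C@@H](CO[Si](C)(C)C(C)(C)C)CC(OC)OC)C=C)cc1OC
F9 | step 4 | (2S,3S)-3-{[tert-butyl(dimethyl)silyl]oxymethyl}-2-(3,4-dimethoxyphenyl)-5,5-dimethoxypentanal | COc1ccc([C@H]([C@@H](CO[Si](C)(C)C(C)(C)C)CC(OC)OC)C=O)cc1OC
F10 | step 4 | 1,1-dibromoalkene from F9, 4-[1,1-dibromo-4-{[tert-butyl(dimethyl)silyl]oxymethyl}-6,6-dimethoxyhex-1-en-3-yl]-1,2-dimethoxybenzene, configuration as in 8 | COc1ccc([C@H]([C@@H](CO[Si](C)(C)C(C)(C)C)CC(OC)OC)C=C(Br)Br)cc1OC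
F11 | step 12 | 3-[(4-methoxyphenyl)methoxy]furan | COc1ccc(COc2ccoc2)cc1
F12 | step 12 | 2-[(1S,2S)-2-{[tert-butyl(dimethyl)silyl]oxymethyl}-1-(3,4-dimethoxyphenyl)-4,4-dimethoxybutyl]-3-hydroxy-4-[(4-methoxyphenyl)methoxy]benzaldehyde | COc1ccc([C@H]([C@@H](CO[Si](C)(C)C(C)(C)C)CC(OC)OC)c2c(C=O)ccc(OCc3ccc(OC)cc3)c2O)cc1OC
F13 | step 12 | 2-[(1S,2S)-2-{[tert-butyl(dimethyl)silyl]oxymethyl}-1-(3,4-dimethoxyphenyl)-4,4-dimethoxybutyl]-3-methoxy-4-[(4-methoxyphenyl)methoxy]benzaldehyde | COc1ccc([C@H]([C@@H](CO[Si](C)(C)C(C)(C)C)CC(OC)OC)c2c(C=O)ccc(OCc3ccc(OC)cc3)c2OC)cc1OC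
F14 | step 12 | 2-[(1S,2S)-1-(3,4-dimethoxyphenyl)-2-(hydroxymethyl)-4-oxobutyl]-4-hydroxy-3-methoxybenzaldehyde (open form, in equilibrium with its lactol) | COc1ccc([C@H]([C@@H](CO)CC=O)c2c(C=O)ccc(O)c2OC)cc1OC
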